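## The problem

The target 12 is a 3,4-dihydroisocoumarin: a benzene ring fused to a six-membered lactone, with the lactone carbonyl C1 on C8a and the saturated C4 on C4a. The benzene ring carries two oxygens meta to each other, a methyl ether at C6 and a free phenol at C8. The C8 phenol lies peri to the lactone carbonyl, and the two oxygens must be told apart at some stage. C3 is the only stereocentre, (R), and bears the ring oxygen and an unbranched eleven-carbon chain ending in a primary alcohol. With no second stereocentre, nothing in the molecule can relay its configuration, so it must come from a catalyst or a chiral building block. The lactone opens under hydroxide or alkoxide, the electron-rich ring is sensitive to oxidants and strong electrophiles, and the primary alcohol needs a mask through the metal-catalysed and Lewis-acid steps. The enabling feature is seen when the lactone ring is cut at O2–C3 and C4a–C4: what remains is a benzoic acid whose carboxyl carbon is C1. Because C8 already holds an oxygen, C4a is the only ortho C–H of that acid. In the ring-opened form C3 is a ketone carbon, so the stereocentre can be postponed to the reduction of a flat C3=C4 enol lactone.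

## Retrosynthesis

**Protecting groups last (12 from 11 from 10).** The O–Si bond of the chain and the O–CH3 bond at C8 are cut last. Phenol 11 is the silyl ether of 12, and 11 comes from the dimethyl ether 10 by chelation-directed cleavage of only the C8 methyl ether, which the peri carbonyl makes possible. A methyl group is kept at O8 until then because a free ortho phenol would compete with the carboxylate in the metal-catalysed step. The chain oxygen is carried as a tert-butyldiphenylsilyl ether, which tolerates warm, weakly acidic media better than smaller silyl groups.

**The stereocentre (10 from 9).** Removing the two hydrogens at C3 and C4 leads to isocoumarin 9, which is achiral and flat. This is preferred over bringing C3 in as a chiral epoxide or alcohol, because those choices force a stoichiometric aryl-metal coupling and a longer chain synthesis. The forward step must add hydrogen to one face of the C3=C4 enol-lactone bond under catalyst control alone.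

**The key disconnection (9 from 7 and 6, through 8).** Cutting C4a–C4 and O2–C3 of 9 gives 2,4-dimethoxybenzoic acid 7 and the sulfoxonium ylide 6; keto acid 8 is the open form that closes to 9. Against a cut at C4–C3 (benzylic anion of an ortho-toluate), this cut needs no pre-installed methyl group and no strong base, and it takes both skeletal bonds and the ring from a commercial acid in one operation. The forward reaction must functionalise the single ortho C–H of 7, transfer the acylmethyl unit from sulfur, and close the ring through oxygen.

**The chain (6 from 3 and 4, through 5; 3 from 1, through 2).** The ylide 6 is cut at its C1–C2 bond into an acyl unit and the methylide derived from trimethylsulfoxonium iodide 4. The acyl unit is acid chloride 5 of the silylated acid 3. Acid 3 comes from 12-hydroxydodecanoic acid 1, which already holds all eleven methylene groups and the terminal oxygen; the doubly silylated 2 is a transient on the way.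

## Roads not taken

**Alternative 1:** Both ring-substituent bonds of the arene, C4a–C4 and C8a–C1, would be made at once. Fluoride would release the aryne from 3,5-dimethoxy-2-(trimethylsilyl)phenyl triflate A1, and dimethyl malonate A2 would insert one C–C bond across it to give methyl 2-(2-methoxy-2-oxoethyl)-4,6-dimethoxybenzoate A3.
- Merits: no transition metal, mild conditions, and the methoxy group beside the aryne bond steers the nucleophile to the distal carbon, which gives exactly the required pattern.
- Weak points: the step closes no ring, brings no chain and sets no stereocentre. A1 is not a commodity and needs several steps. A3 would still have to be C-acylated with 5, decarboxylated and cyclised, and would arrive at the same kind of isocoumarin as 9.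
- Comparison: it is equal in regiocontrol and better in avoiding rhodium and silver. The chosen plan sets against this about five fewer steps and a direct union of 7 and 6. The stereochemical question is the same on both roads.

**Alternative 2:** The cut is at the ring oxygen. A Baeyer–Villiger monooxygenase with air and a recycled nicotinamide cofactor would insert oxygen between C1 and C2 of racemic 2-(11-hydroxyundecyl)-5,7-dimethoxyindan-1-one A4. Mild base would racemise the unreacted ketone, giving (R)-3-(11-hydroxyundecyl)-6,8-dimethoxyisochroman-1-one A5 by dynamic kinetic resolution.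
- Merits: the lactone and the stereocentre arise in one step, the whole racemate can be converted, and the chain alcohol needs no protection.
- Weak points: the enzymes known for this ring expansion take small 2-alkylindanones, whereas A4 has a long lipophilic chain and a methoxy group peri to the carbonyl. The electron-rich aryl group favours the competing aryl migration to a dihydrocoumarin. A4 itself needs several steps, and the C8 ether still has to be cleaved.
- Comparison: if a fitting enzyme were found, this road would be better at the stereochemical point, since ring formation and induction coincide and no pressure hydrogenation is needed. The chosen plan sets against this that both of its catalytic steps belong to reaction classes already shown on 3-substituted, 8-alkoxylated substrates, and that tuning is by ligand choice, not protein engineering.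

**Alternative 3:** The cut is inside the benzene ring at C4a–C8a. Base then acid would make the dioxinone α-carbon of (R)-6-[6,17-bis(tert-butyldimethylsilyloxy)-2,4-dioxoheptadecyl]-2,2-dimethyl-4H-1,3-dioxin-4-one A6 attack the distal ketone. Dehydration and enolisation would give (R)-5-[2,13-bis(tert-butyldimethylsilyloxy)tridecyl]-7-hydroxy-2,2-dimethyl-4H-benzo[d][1,3]dioxin-4-one A7.
- Merits: C3 is carried from a reliable asymmetric source and is never in question. The two phenolic oxygens emerge already differentiated, so methylation of the free one, desilylation and lactonisation onto the dioxinone would give 12 without any ether cleavage.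
- Weak points: A6 needs a chiral alcohol and two Claisen-type chain extensions, some six or seven steps. Its silyloxy group is β to a ketone and prone to elimination under the basic aromatisation conditions. The route is roughly twice as long.
- Comparison: it is better in stereochemical security and in phenol differentiation. The chosen plan sets against this brevity and stable intermediates, and accepts the hydrogenation risk with a fallback.

Key step: step 3

Assumption: the sense of induction of the ruthenium NHC–diamine catalyst in step 4 is taken to invert with the mirror-image ligand pair. The antipode that gives (R)-C3 is used, and the sense is fixed in a first run against both enantiomers on a chiral stationary phase.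

## Route

Step 1
Reactants: 1 12-hydroxydodecanoic acid
Product: 3 12-(tert-butyldiphenylsilyloxy)dodecanoic acid, via tert-butyldiphenylsilyl 12-(tert-butyldiphenylsilyloxy)dodecanoate 2 (not isolated)
Conditions: TBDPSCl (2.3 equiv), imidazole (5 equiv), DMF, 0 °C to rt; then K2CO3, THF–H2O, rt; 1 M HCl to pH 3
Reagents that add atoms: tert-butyldiphenylsilyl chloride, CC(C)(C)[Si](Cl)(c1ccccc1)c1ccccc1
Why: Silylation of both the alcohol and the acid, then selective hydrolysis of the labile silyl ester; the primary silyl ether is stable to aqueous carbonate.

Step 2
Reactants: 3 12-(tert-butyldiphenylsilyloxy)dodecanoic acid; 4 trimethylsulfoxonium iodide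
Product: 6 13-(tert-butyldiphenylsilyloxy)-1-(dimethyloxosulfuranylidene)tridecan-2-one, via 12-(tert-butyldiphenylsilyloxy)dodecanoyl chloride 5 (not isolated)
Conditions: (COCl)2, DMF (cat.), CH2Cl2, 0 °C to rt, evaporate; add to Me3S(O)I (3 equiv)/KOtBu (3 equiv) in THF (pre-refluxed), 0 °C to rt
Reagents that add atoms: none
Why: Acylation of dimethylsulfoxonium methylide by an acid chloride (Corey–Chaykovsky ylide acylation); a second equivalent of methylide deprotonates the first-formed β-keto sulfoxonium salt and gives the stabilised, isolable ylide.

Step 3
Reactants: 7 2,4-dimethoxybenzoic acid; 6 13-(tert-butyldiphenylsilyloxy)-1-(dimethyloxosulfuranylidene)tridecan-2-one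
Product: 9 3-[11-(tert-butyldiphenylsilyloxy)undecyl]-6,8-dimethoxy-1H-isochromen-1-one, via 2-[13-(tert-butyldiphenylsilyloxy)-2-oxotridecyl]-4,6-dimethoxybenzoic acid 8 (not isolated)
Conditions: [Cp*RhCl2]2 (2.5 mol%), AgSbF6 (10 mol%), NaOAc (30 mol%), 7 (1.5 equiv), CF3CH2OH, 80 °C
Reagents that add atoms: none
Why: Chloride abstraction by AgSbF6 gives a cationic Cp*Rh species of trivalent rhodium, which binds the carboxylate of 7 and breaks the only ortho C–H bond (the future C4a–H) by carboxylate-assisted concerted metalation–deprotonation to form a five-membered rhodacycle. The ylide carbon of 6 coordinates, the sulfoxide leaves, and the resulting rhodium carbene inserts into the Rh–aryl bond to create C4a–C4; protodemetalation then releases keto acid 8 and returns the catalyst. The carboxyl oxygen of 8 adds to the ketone carbon in a 6-exo-trig closure and the hemiketal loses water, which forms O2–C3 and the C3=C4 bond of the isocoumarin ring. The closest known reaction type is the Cp*Rh- and (p-cymene)Ru-catalysed C–H acylmethylation and annulation of benzoic acids and benzamides with sulfoxonium ylides to 3-substituted isocoumarins. No stereocentre is created. The step needs site selectivity and single functionalisation, and the substrate secures both, because the methoxy group that becomes the C8 substituent blocks the second ortho position. It also needs closure through oxygen, which follows because the carboxylate is the only nucleophile placed for a six-membered ring. Acid 7 is used in excess because 6 is the more valuable partner, and the tert-butyldiphenylsilyl ether is chosen to withstand the warm fluoroalcohol medium.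

Step 4
Reactants: 9 3-[11-(tert-butyldiphenylsilyloxy)undecyl]-6,8-dimethoxy-1H-isochromen-1-one
Product: 10 (R)-3-[11-(tert-butyldiphenylsilyloxy)undecyl]-6,8-dimethoxyisochroman-1-one
Conditions: H2 (50 bar), precatalyst from Ru(cod)(2-methylallyl)2, SINpEt·HBF4, KOtBu and 1,2-diphenylethane-1,2-diamine (2 mol%), NaOtBu (10 mol%), toluene, 25 °C
Reagents that add atoms: none
Why: Asymmetric hydrogenation of the C3=C4 enol-lactone bond of a 3-substituted isocoumarin with a chiral ruthenium NHC–diamine catalyst (SINpEt is 1,3-bis[1-(1-naphthyl)ethyl]imidazolin-2-ylidene). The substrate is flat, so the chiral pocket of the carbene arms and the diamine alone chooses the face, and the ligand antipode that gives (R)-C3 is used. The arene, the lactone C–O bonds and the silyl ether are not expected to react.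

Step 5
Reactants: 10 (R)-3-[11-(tert-butyldiphenylsilyloxy)undecyl]-6,8-dimethoxyisochroman-1-one
Product: 11 (R)-3-[11-(tert-butyldiphenylsilyloxy)undecyl]-8-hydroxy-6-methoxyisochroman-1-one
Conditions: BCl3 (2 equiv), CH2Cl2, −78 to 0 °C; then H2O
Reagents that add atoms: none
Why: Chelation-controlled Lewis-acid ether cleavage: boron bridges the lactone carbonyl oxygen and the peri C8 methoxy oxygen in a six-membered chelate and chloride removes that methyl group, while the unchelated C6 ether stays. No bond to C3 is broken, so the configuration is kept.

Step 6
Reactants: 11 (R)-3-[11-(tert-butyldiphenylsilyloxy)undecyl]-8-hydroxy-6-methoxyisochroman-1-one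
Product: 12 (R)-8-hydroxy-3-(11-hydroxyundecyl)-6-methoxyisochroman-1-one
Conditions: Bu4NF (1.5 equiv), AcOH (1.5 equiv), THF, 0 °C to rt
Reagents that add atoms: none
Why: Fluoride-mediated cleavage of the Si–O bond; buffering with acetic acid keeps the medium from opening the lactone, and C3 is not involved.

## Compound list

1 | 12-hydroxydodecanoic acid | OCCCCCCCCCCCC(=O)O | starting material
2 | tert-butyldiphenylsilyl 12-(tert-butyldiphenylsilyloxy)dodecanoate | CC(C)(C)[Si](c1ccccc1)(c1ccccc1)OCCCCCCCCCCCC(=O)O[Si](c1ccccc1)(c1ccccc1)C(C)(C)C | intermediate
3 | 12-(tert-butyldiphenylsilyloxy)dodecanoic acid | CC(C)(C)[Si](c1ccccc1)(c1ccccc1)OCCCCCCCCCCCC(=O)O | intermediate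
4 | trimethylsulfoxonium iodide | C[S+](C)(C)=O.[I-] | starting material
5 | 12-(tert-butyldiphenylsilyloxy)dodecanoyl chloride | CC(C)(C)[Si](c1ccccc1)(c1ccccc1)OCCCCCCCCCCCC(=O)Cl | intermediate
6 | 13-(tert-butyldiphenylsilyloxy)-1-(dimethyloxosulfuranylidene)tridecan-2-one | CS(C)(=O)=CC(=O)CCCCCCCCCCCO[Si](c1ccccc1)(c1ccccc1)C(C)(C)C | intermediate
7 | 2,4-dimethoxybenzoic acid | COc1ccc(C(=O)O)c(OC)c1 | starting material
8 | 2-[13-(tert-butyldiphenylsilyloxy)-2-oxotridecyl]-4,6-dimethoxybenzoic acid | COc1cc(OC)c(C(=O)O)c(CC(=O)CCCCCCCCCCCO[Si](c2ccccc2)(c2ccccc2)C(C)(C)C)c1 | intermediate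
9 | 3-[11-(tert-butyldiphenylsilyloxy)undecyl]-6,8-dimethoxy-1H-isochromen-1-one | COc1cc(OC)c2c(c1)C=C(CCCCCCCCCCCO[Si](c3ccccc3)(c3ccccc3)C(C)(C)C)OC2=O | intermediate
10 | (R)-3-[11-(tert-butyldiphenylsilyloxy)undecyl]-6,8-dimethoxyisochroman-1-one | COc1cc(OC)c2c(c1)C[C@@H](CCCCCCCCCCCO[Si](c3ccccc3)(c3ccccc3)C(C)(C)C)OC2=O | intermediate
11 | (R)-3-[11-(tert-butyldiphenylsilyloxy)undecyl]-8-hydroxy-6-methoxyisochroman-1-one | COc1cc(O)c2c(c1)C[C@@H](CCCCCCCCCCCO[Si](c3ccccc3)(c3ccccc3)C(C)(C)C)OC2=O | intermediate
12 | (R)-8-hydroxy-3-(11-hydroxyundecyl)-6-methoxyisochroman-1-one | COc1cc(O)c2c(c1)C[C@@H](CCCCCCCCCCCO)OC2=O | target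

## Step count and risks

Total step count: 6. Longest linear sequence: 6 steps (1 to 3 to 6 to 9 to 10 to 11 to 12); acid 7 enters at step 3.

**Step 3 (key step).** The likely failures are slow C–H metalation of the twisted, electron-rich acid, so that protonation or self-condensation of the ylide outruns carbene transfer. Silver-promoted loss of carbon dioxide from 7 is also possible, as is arrest at the open keto acid before dehydration. The fallback builds the same ring by benzylic anion chemistry. It sets out from 3, which is converted with carbonyldiimidazole and N,O-dimethylhydroxylamine hydrochloride into N-methoxy-N-methyl-12-(tert-butyldiphenylsilyloxy)dodecanamide F1. Commercial methyl 2,4-dimethoxy-6-methylbenzoate F2 is deprotonated at the benzylic methyl group with LiN(iPr)2 in THF at −78 °C and acylated with F1 to give methyl 2-[13-(tert-butyldiphenylsilyloxy)-2-oxotridecyl]-4,6-dimethoxybenzoate F3. Enol lactonisation of F3 with loss of methanol, under trifluoroacetic acid or catalytic p-toluenesulfonic acid in hot toluene, returns to the route at 9.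

**Step 4.** This is the main risk of the route. Facial selectivity may be poor, because an unbranched alkyl chain offers the catalyst less steric contrast than an aryl group at C3. Turnover may be slow, because the electron-rich pyranone is reluctant to give up its conjugation. The fallback reduces a ketone, not an alkene. It sets out from 9, which is opened with LiOH in THF–H2O to the carboxylate of 8. A ketoreductase chosen from a commercial panel, with cofactor recycling by isopropanol, reduces the ketone to (R)-2-[13-(tert-butyldiphenylsilyloxy)-2-hydroxytridecyl]-4,6-dimethoxybenzoic acid F4. Acidification closes the lactone with retention at C3 and returns to the route at 10.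

**Step 5.** The silyl ether may be lost to the Lewis acid, or the C6 ether may be attacked if the mixture warms too far. The fallback changes the C8 protecting group so that no ether cleavage by boron is needed. Commercial 2-(benzyloxy)-4-methoxybenzaldehyde F5 is oxidised (Pinnick oxidation) to 2-(benzyloxy)-4-methoxybenzoic acid F6. F6 is joined with 6 under the conditions of step 3 to give 8-(benzyloxy)-3-[11-(tert-butyldiphenylsilyloxy)undecyl]-6-methoxy-1H-isochromen-1-one F7. Hydrogenation as in step 4 gives (R)-8-(benzyloxy)-3-[11-(tert-butyldiphenylsilyloxy)undecyl]-6-methoxyisochroman-1-one F8. Hydrogenolysis of F8 with H2 over Pd/C (palladium on carbon) in ethyl acetate returns to the route at 11.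

**Step 2.** Hydrogen chloride from the chlorination may attack the silyl ether, and the basic methylide may eliminate the acid chloride to a ketene that dimerises. The fallback uses an ester as the acyl donor. It sets out from 3, which is methylated with MeI and K2CO3 in DMF to methyl 12-(tert-butyldiphenylsilyloxy)dodecanoate F9. Heating F9 with the methylide from 4 and KOtBu in THF, with loss of methanol, returns to the route at 6.

## Further compounds

F1 | step 3 | N-methoxy-N-methyl-12-(tert-butyldiphenylsilyloxy)dodecanamide | CON(C)C(=O)CCCCCCCCCCCO[Si](c1ccccc1)(c1ccccc1)C(C)(C)C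
F2 | step 3 | methyl 2,4-dimethoxy-6-methylbenzoate | COC(=O)c1c(C)cc(OC)cc1OC
F3 | step 3 | methyl 2-[13-(tert-butyldiphenylsilyloxy)-2-oxotridecyl]-4,6-dimethoxybenzoate | COC(=O)c1c(CC(=O)CCCCCCCCCCCO[Si](c2ccccc2)(c2ccccc2)C(C)(C)C)cc(OC)cc1OC
F4 | step 4 | (R)-2-[13-(tert-butyldiphenylsilyloxy)-2-hydroxytridecyl]-4,6-dimethoxybenzoic acid | COc1cc(OC)c(C(=O)O)c(C[C@@H](CCCCCCCCCCCO[Si](c2ccccc2)(c2ccccc2)C(C)(C)C)O)c1
F5 | step 5 | 2-(benzyloxy)-4-methoxybenzaldehyde | COc1ccc(C=O)c(OCc2ccccc2)c1
F6 | step 5 | 2-(benzyloxy)-4-methoxybenzoic acid | COc1ccc(C(=O)O)c(OCc2ccccc2)c1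
F7 | step 5 | 8-(benzyloxy)-3-[11-(tert-butyldiphenylsilyloxy)undecyl]-6-methoxy-1H-isochromen-1-one | COc1cc(OCc3ccccc3)c2c(c1)C=C(CCCCCCCCCCCO[Si](c3ccccc3)(c3ccccc3)C(C)(C)C)OC2=O
F8 | step 5 | (R)-8-(benzyloxy)-3-[11-(tert-butyldiphenylsilyloxy)undecyl]-6-methoxyisochroman-1-one | COc1cc(OCc3ccccc3)c2c(c1)C[C@@H](CCCCCCCCCCCO[Si](c3ccccc3)(c3ccccc3)C(C)(C)C)OC2=O
F9 | step 2 | methyl 12-(tert-butyldiphenylsilyloxy)dodecanoate | COC(=O)CCCCCCCCCCCO[Si](c1ccccc1)(c1ccccc1)C(C)(C)C
A1 | alternative 1 | 3,5-dimethoxy-2-(trimethylsilyl)phenyl trifluoromethanesulfonate | COc1cc(OC)c([Si](C)(C)C)c(OS(=O)(=O)C(F)(F)F)c1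
A2 | alternative 1 | dimethyl malonate | COC(=O)CC(=O)OC
A3 | alternative 1 | methyl 2-(2-methoxy-2-oxoethyl)-4,6-dimethoxybenzoate | COC(=O)Cc1cc(OC)cc(OC)c1C(=O)OC
A4 | alternative 2 | racemic 2-(11-hydroxyundecyl)-5,7-dimethoxyindan-1-one | COc1cc(OC)c2c(c1)CC(CCCCCCCCCCCO)C2=O
A5 | alternative 2 | (R)-3-(11-hydroxyundecyl)-6,8-dimethoxyisochroman-1-one | COc1cc(OC)c2c(c1)C[C@@H](CCCCCCCCCCCO)OC2=O
A6 | alternative 3 | (R)-6-[6,17-bis(tert-butyldimethylsilyloxy)-2,4-dioxoheptadecyl]-2,2-dimethyl-4H-1,3-dioxin-4-one | CC1(C)OC(=O)C=C(CC(=O)CC(=O)C[C@@H](CCCCCCCCCCCO[Si](C)(C)C(C)(C)C)O[Si](C)(C)C(C)(C)C)O1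
A7 | alternative 3 | (R)-5-[2,13-bis(tert-butyldimethylsilyloxy)tridecyl]-7-hydroxy-2,2-dimethyl-4H-benzo[d][1,3]dioxin-4-one | CC1(C)OC(=O)c2c(C[C@@H](CCCCCCCCCCCO[Si](C)(C)C(C)(C)C)O[Si](C)(C)C(C)(C)C)cc(O)cc2O1
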